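**Retrosynthetic overview**

- The strategy rests on the trans pair of arylmethyl groups on the γ-butyrolactone ring (O1, C2 carbonyl, C3, C4, C5). C3 (α to C2=O) carries the ring A benzyl carbon C6 and C4 (β) carries the ring B benzyl carbon C7, so both can be installed across the C3=C4 bond of a butenolide.
- Late stage: the ring A phenol is released from a benzyl ether, the C5 methylene comes from a menthyloxy acetal carbon (opening, reduction, relactonization), and the C7 methylene comes from a dithiane carbon (desulfurization).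
- Key disconnection: C4–C7 by conjugate addition of lithiated 2-(3,4-dimethoxyphenyl)-1,3-dithiane to (5R)-5-menthyloxyfuran-2(5H)-one, and C3–C6 by benzylation of the resulting enolate with 3-(benzyloxy)-4,5-dimethoxybenzyl bromide.
- Precursors: the butenolide from furfural (photooxygenation) and (−)-menthol; the dithiane from veratraldehyde; the bromide from 3-hydroxy-4,5-dimethoxybenzaldehyde (benzylation, reduction, bromination).
- Ring order: the five-membered lactone ring is made first (step 1) and carried throughout; it is opened and re-closed once (step 9). The dithiane is a temporary ring, and no carbocycle is built.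

Key step: step 7

Remark: ring A is the 3-hydroxy-4,5-dimethoxyphenyl ring (on C6) and ring B the 3,4-dimethoxyphenyl ring (on C7). "Menthyloxy" means (1R,2S,5R)-2-isopropyl-5-methylcyclohexyloxy. 3-Hydroxy-4,5-dimethoxybenzaldehyde is taken as a purchasable compound.

**Route**

Step 1
Reactants: 1 furfural
Product: 3 5-hydroxyfuran-2(5H)-one, via furfural endoperoxide 2 (not isolated)
Conditions: O2, visible light, cat. methylene blue (C16H18ClN3S), MeOH, 15–20 °C
Reagents that add atoms: dioxygen, O=O
Why: Dye-sensitized singlet-oxygen [4+2] cycloaddition to the furan gives endoperoxide 2, and methanol attack at its formyl group fragments the C–CHO bond with O–O cleavage (methyl formate lost) to leave the racemic γ-hydroxybutenolide, a standard furfural photooxygenation that sets no controlled stereocenter.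

Step 2
Reactants: 3 5-hydroxyfuran-2(5H)-one; 4 (−)-menthol
Product: 5 (5R)-5-[(1R,2S,5R)-menthyloxy]furan-2(5H)-one
Conditions: cat. p-toluenesulfonic acid monohydrate, toluene, reflux, Dean–Stark; crystallization from petroleum ether, −20 °C; mother liquor re-equilibrated with the same acid and recrystallized
Reagents that add atoms: none
Why: Acid-catalysed acetalization of the pseudoacid through an acyloxy-oxocarbenium ion gives both C5 epimers, which interconvert under the acid, and the 5R epimer is expected to be the crystalline one, so crystallization with recycling of the mother liquor (crystallization-induced diastereomer enrichment) should deliver the single 5R acetal.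

Step 3
Reactants: 6 veratraldehyde
Product: 7 2-(3,4-dimethoxyphenyl)-1,3-dithiane
Conditions: HS(CH2)3SH, cat. BF3·OEt2, CH2Cl2, 0 °C → rt
Reagents that add atoms: propane-1,3-dithiol, SCCCS
Why: Lewis-acid-catalysed dithioacetalization of an aromatic aldehyde is a reliable condensation and turns the aldehyde carbon into an acyl-anion equivalent (umpolung) that is later reduced to C7.

Step 4
Reactants: 8 3-hydroxy-4,5-dimethoxybenzaldehyde
Product: 9 3-(benzyloxy)-4,5-dimethoxybenzaldehyde
Conditions: BnBr, K2CO3, DMF, rt
Reagents that add atoms: benzyl bromide, BrCc1ccccc1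
Why: Williamson etherification of the phenoxide masks the only acidic proton of ring A with a group that tolerates organolithium, nickel and borohydride chemistry and is removed last by hydrogenolysis.

Step 5
Reactants: 9 3-(benzyloxy)-4,5-dimethoxybenzaldehyde
Product: 10 [3-(benzyloxy)-4,5-dimethoxyphenyl]methanol
Conditions: NaBH4, MeOH, 0 °C → rt
Reagents that add atoms: none
Why: Borohydride reduction of an aryl aldehyde to the benzylic alcohol is chemoselective in the presence of aryl ethers.

Step 6
Reactants: 10 [3-(benzyloxy)-4,5-dimethoxyphenyl]methanol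
Product: 11 3-(benzyloxy)-4,5-dimethoxybenzyl bromide
Conditions: PBr3, Et2O, 0 °C; used directly after short filtration
Reagents that add atoms: phosphorus tribromide, BrP(Br)Br
Why: Activation of the benzylic alcohol as a bromophosphite followed by SN2 displacement by bromide gives the benzylic bromide without touching the aryl ethers, and immediate use avoids decomposition of this electron-rich halide.

Step 7
Reactants: 7 2-(3,4-dimethoxyphenyl)-1,3-dithiane; 5 (5R)-5-[(1R,2S,5R)-menthyloxy]furan-2(5H)-one; 11 3-(benzyloxy)-4,5-dimethoxybenzyl bromide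
Product: 14 (3R,4R,5R)-3-[3-(benzyloxy)-4,5-dimethoxybenzyl]-4-[2-(3,4-dimethoxyphenyl)-1,3-dithian-2-yl]-5-[(1R,2S,5R)-menthyloxy]dihydrofuran-2(3H)-one, via 2-lithio-2-(3,4-dimethoxyphenyl)-1,3-dithiane 12 (not isolated), via lithium enolate 13 (not isolated)
Conditions: 7, n-BuLi, THF, −78 → −20 °C; −78 °C, then 5; then 11, DMPU, −78 °C → rt; aq. NH4Cl
Reagents that add atoms: none
Why: n-BuLi removes the C2–H of 7 to give the sulfur-stabilized benzylic carbanion 12, which adds in Michael fashion to C4 of butenolide 5 to form C4–C7 and lithium enolate 13, and SN2 attack of C3 of 13 on bromide 11 (DMPU loosening the enolate aggregate) forms C3–C6. The closest known reaction type is the tandem conjugate addition–enolate alkylation of 2-aryl-2-lithio-1,3-dithianes with 5-alkoxyfuran-2(5H)-ones and benzylic bromides, a known three-component coupling. No ring is closed: the lactone ring of 5 is carried through intact and the dithiane is a preformed ring. C4 is set by approach of the bulky nucleophile to the face opposite the C5 menthyloxy group, the 5R acetal carbon being the control element, and C3 is set by alkylation on the face opposite the large C4 aryldithianyl group, so the 3,4-trans-4,5-trans (3R,4R,5R) adduct should result. The step needs 1,4- over 1,2-addition, which the soft, delocalized and hindered aryldithianyl anion at −78 °C in THF secures, and clean C-monoalkylation, which the reactive benzylic bromide, the polar additive and the shielded C3–H of the product secure.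

Step 8
Reactants: 14 (3R,4R,5R)-3-[3-(benzyloxy)-4,5-dimethoxybenzyl]-4-[2-(3,4-dimethoxyphenyl)-1,3-dithian-2-yl]-5-[(1R,2S,5R)-menthyloxy]dihydrofuran-2(3H)-one
Product: 15 (3R,4R,5R)-3-[3-(benzyloxy)-4,5-dimethoxybenzyl]-4-(3,4-dimethoxybenzyl)-5-[(1R,2S,5R)-menthyloxy]dihydrofuran-2(3H)-one
Conditions: Raney Ni (W-2, washed neutral), EtOH/THF, rt → 60 °C
Reagents that add atoms: none
Why: Raney nickel hydrogenolysis of both benzylic C–S bonds (Mozingo-type desulfurization) turns the dithiane carbon into the C7 methylene, and under neutral, mild conditions the acyl acetal, the lactone, the benzyl ether and the three ring stereocenters (none at the reacting carbon) should be unaffected.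

Step 9
Reactants: 15 (3R,4R,5R)-3-[3-(benzyloxy)-4,5-dimethoxybenzyl]-4-(3,4-dimethoxybenzyl)-5-[(1R,2S,5R)-menthyloxy]dihydrofuran-2(3H)-one
Product: 18 (3R,4R)-3-[3-(benzyloxy)-4,5-dimethoxybenzyl]-4-(3,4-dimethoxybenzyl)dihydrofuran-2(3H)-one, via potassium 4-oxobutanoate 16 (not isolated), via potassium 4-hydroxybutanoate 17 (not isolated)
Conditions: KOH, NaBH4, EtOH/H2O, 0 °C → rt; then 2 M HCl to pH 1, rt
Reagents that add atoms: potassium hydroxide, [K+].[OH-] (its oxygen enters the carboxylate of 16 and 17 and can remain as the carbonyl oxygen of 18)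
Why: Saponification of the acyl acetal opens the ring and the hemiacetal expels menthoxide to unmask the C5 aldehyde 16, which borohydride already present reduces at once to alcohol 17, and acidification re-closes the γ-hydroxy acid to the five-membered lactone (acid-catalysed lactonization) without touching C3 or C4, so the 3R,4R trans relationship from step 7 is kept.

Step 10
Reactants: 18 (3R,4R)-3-[3-(benzyloxy)-4,5-dimethoxybenzyl]-4-(3,4-dimethoxybenzyl)dihydrofuran-2(3H)-one
Product: 19 (3R,4R)-4-(3,4-dimethoxybenzyl)-3-(3-hydroxy-4,5-dimethoxybenzyl)dihydrofuran-2(3H)-one (CNP0246971.1)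
Conditions: H2 (1 atm), 10% Pd/C, EtOAc/EtOH, rt
Reagents that add atoms: none
Why: Palladium-catalysed hydrogenolysis cleaves only the benzyl aryl ether, since the lactone, the methyl ethers and the non-oxygenated benzylic methylenes C6 and C7 are inert, so the phenol is released with both stereocenters untouched.

**Compound list**

1 | furfural | O=Cc1ccco1 | starting material
2 | furfural endoperoxide (2,3,7-trioxabicyclo[2.2.1]hept-5-ene-1-carbaldehyde, racemic) | O=CC12C=CC(OO1)O2 | intermediate
3 | 5-hydroxyfuran-2(5H)-one (racemic) | O=C1C=CC(O)O1 | intermediate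
4 | (−)-menthol, (1R,2S,5R)-2-isopropyl-5-methylcyclohexanol | C[C@@H]1CC[C@H]([C@@H](C1)O)C(C)C | starting material
5 | (5R)-5-[(1R,2S,5R)-menthyloxy]furan-2(5H)-one | C[C@@H]1CC[C@H]([C@@H](C1)O[C@H]1C=CC(=O)O1)C(C)C | intermediate
6 | veratraldehyde (3,4-dimethoxybenzaldehyde) | COc1ccc(C=O)cc1OC | starting material
7 | 2-(3,4-dimethoxyphenyl)-1,3-dithiane | COc1ccc(C2SCCCS2)cc1OC | intermediate
8 | 3-hydroxy-4,5-dimethoxybenzaldehyde | COc1cc(C=O)cc(O)c1OC | starting material
9 | 3-(benzyloxy)-4,5-dimethoxybenzaldehyde | COc1cc(C=O)cc(OCc2ccccc2)c1OC | intermediate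
10 | [3-(benzyloxy)-4,5-dimethoxyphenyl]methanol | COc1cc(CO)cc(OCc2ccccc2)c1OC | intermediate
11 | 3-(benzyloxy)-4,5-dimethoxybenzyl bromide | COc1cc(CBr)cc(OCc2ccccc2)c1OC | intermediate
12 | 2-lithio-2-(3,4-dimethoxyphenyl)-1,3-dithiane | [Li]C1(SCCCS1)c1ccc(OC)c(OC)c1 | intermediate
13 | lithium enolate of (4R,5R)-4-[2-(3,4-dimethoxyphenyl)-1,3-dithian-2-yl]-5-[(1R,2S,5R)-menthyloxy]dihydrofuran-2(3H)-one | COc1ccc(C2(SCCCS2)[C@H]2[C@H](O[C@@H]3C[C@H](C)CC[C@H]3C(C)C)OC(O[Li])=C2)cc1OC | intermediate
14 | (3R,4R,5R)-3-[3-(benzyloxy)-4,5-dimethoxybenzyl]-4-[2-(3,4-dimethoxyphenyl)-1,3-dithian-2-yl]-5-[(1R,2S,5R)-menthyloxy]dihydrofuran-2(3H)-one | COc1ccc(C2(SCCCS2)[C@H]2[C@H](O[C@@H]3C[C@H](C)CC[C@H]3C(C)C)OC(=O)[C@@H]2Cc2cc(OCc3ccccc3)c(OC)c(OC)c2)cc1OC | intermediate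
15 | (3R,4R,5R)-3-[3-(benzyloxy)-4,5-dimethoxybenzyl]-4-(3,4-dimethoxybenzyl)-5-[(1R,2S,5R)-menthyloxy]dihydrofuran-2(3H)-one | COc1ccc(C[C@H]2[C@H](O[C@@H]3C[C@H](C)CC[C@H]3C(C)C)OC(=O)[C@@H]2Cc2cc(OCc3ccccc3)c(OC)c(OC)c2)cc1OC | intermediate
16 | potassium (2R,3R)-2-[3-(benzyloxy)-4,5-dimethoxybenzyl]-3-(3,4-dimethoxybenzyl)-4-oxobutanoate | COc1ccc(C[C@@H](C=O)[C@@H](Cc2cc(OCc3ccccc3)c(OC)c(OC)c2)C(=O)[O-])cc1OC.[K+] | intermediate
17 | potassium (2R,3R)-2-[3-(benzyloxy)-4,5-dimethoxybenzyl]-3-(3,4-dimethoxybenzyl)-4-hydroxybutanoate | COc1ccc(C[C@@H](CO)[C@@H](Cc2cc(OCc3ccccc3)c(OC)c(OC)c2)C(=O)[O-])cc1OC.[K+] | intermediate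
18 | (3R,4R)-3-[3-(benzyloxy)-4,5-dimethoxybenzyl]-4-(3,4-dimethoxybenzyl)dihydrofuran-2(3H)-one | COc1ccc(C[C@H]2COC(=O)[C@@H]2Cc2cc(OCc3ccccc3)c(OC)c(OC)c2)cc1OC | intermediate
19 | (3R,4R)-4-(3,4-dimethoxybenzyl)-3-(3-hydroxy-4,5-dimethoxybenzyl)dihydrofuran-2(3H)-one (CNP0246971.1) | COc1ccc(C[C@H]2COC(=O)[C@@H]2Cc2cc(O)c(OC)c(OC)c2)cc1OC | target

**Step count**

Total step count: 10. Longest linear sequence: 7 steps (8 → 9 → 10 → 11 → 14 → 15 → 18 → 19, steps 4 to 10).

**Steps most likely to fail**

1. Step 7. The one-pot coupling can stall after the Michael addition through enolate aggregation or proton transfer. Incomplete addition could also leave lithiated dithiane to be benzylated by 11, and some 1,2-addition is possible.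
   Fallback: setting out from 5 and 7, the conjugate addition is run alone (n-BuLi, THF, −78 °C) and quenched cold with aq. NH4Cl. The Michael adduct (4R,5R)-4-[2-(3,4-dimethoxyphenyl)-1,3-dithian-2-yl]-5-[(1R,2S,5R)-menthyloxy]dihydrofuran-2(3H)-one F1 is isolated and purified. In a separate operation it is enolized with LiN(iPr)2 in THF/DMPU at −78 °C and benzylated with 11, anti to the C4 group, which brings the route back at 14.

2. Step 8. Nickel can partly hydrogenolyse the benzyl ether, or C–S cleavage can stall at the hindered quaternary benzylic carbon.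
   Fallback: setting out from 14, the dithiane is removed by a radical chain reduction instead of surface hydrogenolysis: n-Bu3SnH in excess with 2,2'-azobis(2-methylpropionitrile) in refluxing toluene, through homolysis of the benzylic C–S bonds. This leaves the benzyl ether and the acyl acetal alone and comes back to the route at 15; no new compound is made on the way (F0).

3. Step 9. The unmasked C5 aldehyde is α to C4 and could epimerize in the basic medium before hydride capture, or opening of the hindered acyl acetal could be slow.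
   Fallback: setting out from 15, the menthyl acetal is first hydrolysed under acid (aq. HCl, dioxane, 60 °C) to the pseudoacid (3R,4R)-3-[3-(benzyloxy)-4,5-dimethoxybenzyl]-4-(3,4-dimethoxybenzyl)-5-hydroxydihydrofuran-2(3H)-one F2 (C5 epimers). Its ring-chain aldehyde form is then reduced with NaBH4 in EtOH at 0 °C in the presence of one equivalent of NaHCO3, and acidification relactonizes, coming back to the route at 18.

**Further compounds**

F1 | step 7 | (4R,5R)-4-[2-(3,4-dimethoxyphenyl)-1,3-dithian-2-yl]-5-[(1R,2S,5R)-menthyloxy]dihydrofuran-2(3H)-one | COc1ccc(C2(SCCCS2)[C@H]2[C@H](O[C@@H]3C[C@H](C)CC[C@H]3C(C)C)OC(=O)C2)cc1OC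
F0 | step 8 | none | none
F2 | step 9 | (3R,4R)-3-[3-(benzyloxy)-4,5-dimethoxybenzyl]-4-(3,4-dimethoxybenzyl)-5-hydroxydihydrofuran-2(3H)-one (C5 epimers) | COc1ccc(C[C@H]2C(O)OC(=O)[C@@H]2Cc2cc(OCc3ccccc3)c(OC)c(OC)c2)cc1OC
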